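The target is achiral. The real problem is the handle-free thirteen-methylene tether C7–C19 that links alkyne carbon C6 to C2 of the furan ring. Everything rests on cutting its C17–C18 CH2–CH2 bond back to two carboxylic acids. In one cathodic, nickel-mediated operation the N-hydroxyphthalimide esters of both acids lose CO2 and their primary radicals are joined. This completes the C23 skeleton without exposing the furan to oxidation. The precursors are the activated ester of purchased 3-(furan-2-yl)propanoic acid and the activated ester of an eighteen-carbon alkynedioic acid monomethyl ester. The latter is assembled from hex-5-ynoic acid and 12-bromododecanol by acetylide alkylation at C6–C7.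

Key step: step 7

Remark: the SMILES holds no stereocentre and no stereogenic double bond, so there is no enantiomer to select; chain numbering runs from the carboxyl carbon (C1) to the CH2 on the furan (C19).

Step 1
Reactants: 1 12-bromododecan-1-ol
Product: 2 (12-bromododecyloxy)(tert-butyl)dimethylsilane
Conditions: TBSCl (1.1 equiv), imidazole (2 equiv), CH2Cl2, 0 °C to rt
Reagents that add atoms: tert-butyldimethylsilyl chloride, CC(C)(C)[Si](C)(C)Cl
Why: Imidazole-promoted silylation of a primary alcohol, run in CH2Cl2 at or below room temperature so that imidazole does not displace the primary bromide; the ether masks the O–H that would quench the acetylide in step 2.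

Step 2
Reactants: 3 hex-5-ynoic acid (1.3 equiv), 2 (12-bromododecyloxy)(tert-butyl)dimethylsilane
Product: 6 18-(tert-butyldimethylsilyloxy)octadec-5-ynoic acid, via dilithio hex-5-ynoate 4 (not isolated), via lithium silyloxyoctadecynoate 5 (not isolated)
Conditions: n-BuLi (2.0 equiv per 3), THF, −78 to 0 °C; DMPU, then 2, NaI (10 mol %), 0 °C to rt; cold 0.5 M HCl to pH 3–4; crude acid carried on
Reagents that add atoms: n-butyllithium, [Li]CCCC (supplies only the lithium of 4 and 5; no atom of it remains in 6)
Why: SN2 alkylation of a carboxylate–acetylide dianion, in which the far more basic carbon terminus attacks the unhindered primary bromide (helped by DMPU and in situ Finkelstein exchange) to form C6–C7; the silyl ether is inert to the base, and any silyl loss in the short acidic work-up is harmless because step 3 removes the group anyway.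

Step 3
Reactants: 6 18-(tert-butyldimethylsilyloxy)octadec-5-ynoic acid
Product: 7 methyl 18-hydroxyoctadec-5-ynoate
Conditions: HCl (1.25 M in MeOH), rt to 40 °C
Reagents that add atoms: methanol, CO
Why: Fischer esterification and acid-catalysed methanolysis of the primary silyl ether proceed side by side and leave the internal alkyne untouched, so one operation differentiates the chain ends (C1 ester, C18 alcohol); the excess of 3 becomes volatile methyl hex-5-ynoate, which is easily removed.

Step 4
Reactants: 7 methyl 18-hydroxyoctadec-5-ynoate
Product: 9 18-methoxy-18-oxooctadec-13-ynoic acid, via methyl 18-oxooctadec-5-ynoate 8 (not isolated)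
Conditions: TEMPO (20 mol %), PhI(OAc)2 (2.2 equiv), CH2Cl2/H2O (2:1), rt
Reagents that add atoms: water, O
Why: Oxoammonium (TEMPO/PhI(OAc)2) oxidation takes the primary alcohol to aldehyde 8, whose hydrate is oxidised on to the acid; the metal-free, nearly neutral medium spares alkyne and methyl ester, and the two-phase solvent keeps the lipophilic chain dissolved.

Step 5
Reactants: 9 18-methoxy-18-oxooctadec-13-ynoic acid, 10 N-hydroxyphthalimide
Product: 11 1-methyl 18-(1,3-dioxoisoindolin-2-yl) octadec-5-ynedioate
Conditions: DIC (1.1 equiv), DMAP (10 mol %), CH2Cl2, rt; short silica plug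
Reagents that add atoms: none
Why: Steglich-type carbodiimide esterification, in which DIC activates the only free carboxyl group and DMAP relays the acyl group to the N–OH of 10, with the methyl ester and alkyne as bystanders.

Step 6
Reactants: 12 3-(furan-2-yl)propanoic acid, 10 N-hydroxyphthalimide
Product: 13 1,3-dioxoisoindolin-2-yl 3-(furan-2-yl)propanoate
Conditions: DIC (1.1 equiv), DMAP (10 mol %), CH2Cl2, rt; recrystallisation or silica plug
Reagents that add atoms: none
Why: The same Steglich-type activation as in step 5, to which the furan ring is indifferent, and it is easily run on the larger scale needed because this ester is used in excess.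

Step 7
Reactants: 11 1-methyl 18-(1,3-dioxoisoindolin-2-yl) octadec-5-ynedioate (limiting), 13 1,3-dioxoisoindolin-2-yl 3-(furan-2-yl)propanoate (3 equiv)
Product: 14 methyl 19-(furan-2-yl)nonadec-5-ynoate
Conditions: NiCl2·6H2O (20 mol %), 2,6-bis(pyrazol-1-yl)pyridine (20 mol %), AgNO3 (substoichiometric, plates Ag nanoparticles on the cathode), NaI (electrolyte), NMP, (+)Mg/(−)RVC, undivided cell, constant current until both esters are consumed, rt; aq NH4Cl work-up
Reagents that add atoms: none
Why: Low-valent nickel formed at the silver-coated cathode passes one electron to each phthalimide ester, which fragments to phthalimide anion, CO2 and a primary radical, namely 2-(furan-2-yl)ethyl (C18–C19) from 13 and 17-methoxy-17-oxoheptadec-12-yn-1-yl (C1–C17) from 11. The tridentate-ligated nickel takes up the two radicals one after the other and reductive elimination from the dialkylnickel species makes the C17–C18 bond; this is the known Ni-electrocatalytic doubly decarboxylative C(sp3)–C(sp3) coupling of two primary redox-active esters, a reductive counterpart of mixed Kolbe electrolysis. No ring is closed and no stereocentre is created. The only selectivity required is cross- over homo-coupling, which is tilted statistically by the threefold excess of the cheap ester 13, and sorting should be simple because the furan–furan dimer carries no ester, 14 one and the chain–chain dimer two. The substrate itself blocks side paths: ten methylenes (C7–C16) separate the C17 radical from the alkyne so no 5- or 6-exo closure is possible, a 1,2-furyl shift in the furylethyl radical is degenerate, and the internal alkyne offers silver no acidic C–H. The methyl ester is inert, and the electron-rich furan sees only reducing potentials, unlike in an anodic Kolbe electrolysis where it would be oxidised first.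

Step 8
Reactants: 14 methyl 19-(furan-2-yl)nonadec-5-ynoate
Product: 16 19-(furan-2-yl)nonadec-5-ynoic acid (target), via lithium furylnonadecynoate 15 (not isolated)
Conditions: LiOH·H2O (3 equiv), THF/H2O (3:1), rt; 0.5 M HCl dropwise, 0 °C, to pH 4; EtOAc extraction
Reagents that add atoms: lithium hydroxide, [Li+].[OH-]
Why: Ordinary BAc2 saponification of an unhindered methyl ester, which furan and internal alkyne tolerate; the cold, controlled acidification only to pH 4 avoids acid-induced opening of the 2-alkylfuran.

Compound list
1 | 12-bromododecan-1-ol | OCCCCCCCCCCCCBr | starting material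
2 | (12-bromododecyloxy)(tert-butyl)dimethylsilane | BrCCCCCCCCCCCCO[Si](C)(C)C(C)(C)C | intermediate
3 | hex-5-ynoic acid | C#CCCCC(=O)O | starting material
4 | dilithium carboxylate–acetylide of hex-5-ynoic acid | [Li+].[Li+].[C-]#CCCCC(=O)[O-] | intermediate (not isolated)
5 | lithium 18-(tert-butyldimethylsilyloxy)octadec-5-ynoate | [Li+].[O-]C(=O)CCCC#CCCCCCCCCCCCCO[Si](C)(C)C(C)(C)C | intermediate (not isolated)
6 | 18-(tert-butyldimethylsilyloxy)octadec-5-ynoic acid | O=C(O)CCCC#CCCCCCCCCCCCCO[Si](C)(C)C(C)(C)C | intermediate
7 | methyl 18-hydroxyoctadec-5-ynoate | COC(=O)CCCC#CCCCCCCCCCCCCO | intermediate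
8 | methyl 18-oxooctadec-5-ynoate | COC(=O)CCCC#CCCCCCCCCCCCC=O | intermediate (not isolated)
9 | 18-methoxy-18-oxooctadec-13-ynoic acid | COC(=O)CCCC#CCCCCCCCCCCCC(=O)O | intermediate
10 | N-hydroxyphthalimide | ON1C(=O)c2ccccc2C1=O | starting material
11 | 1-methyl 18-(1,3-dioxoisoindolin-2-yl) octadec-5-ynedioate | COC(=O)CCCC#CCCCCCCCCCCCC(=O)ON1C(=O)c2ccccc2C1=O | intermediate
12 | 3-(furan-2-yl)propanoic acid | O=C(O)CCc1ccco1 | starting material
13 | 1,3-dioxoisoindolin-2-yl 3-(furan-2-yl)propanoate | O=C(CCc1ccco1)ON1C(=O)c2ccccc2C1=O | intermediate
14 | methyl 19-(furan-2-yl)nonadec-5-ynoate | COC(=O)CCCC#CCCCCCCCCCCCCCc1ccco1 | intermediate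
15 | lithium 19-(furan-2-yl)nonadec-5-ynoate | [Li+].[O-]C(=O)CCCC#CCCCCCCCCCCCCCc1ccco1 | intermediate (not isolated)
16 | 19-(furan-2-yl)nonadec-5-ynoic acid | O=C(O)CCCC#CCCCCCCCCCCCCCc1ccco1 | target

Total step count: 8. Longest linear sequence: 7 (steps 1, 2, 3, 4, 5, 7, 8); step 6 is the one-step side branch.

Steps most likely to fail

(a) Step 7.
- **Risk:** Cross-coupling may be eroded by statistical homo-coupling, premature reduction of the radicals to C–H, β-hydride elimination at alkylnickel, or binding of the internal alkyne to low-valent nickel.
- **Change of approach:** The fallback keeps the C17–C18 bond but replaces the radical–radical union by a decarboxylative Negishi-type alkyl–alkyl coupling. Only 11 then acts as radical source and the furan half arrives as a preformed nucleophile, so cross-selectivity is built in.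
- **Route:** Commercial 2-(furan-2-yl)ethanol is brominated under Appel conditions (CBr4, PPh3, CH2Cl2, 0 °C) to 2-(2-bromoethyl)furan F1. Magnesium in THF converts it to [2-(furan-2-yl)ethyl]magnesium bromide F2. ZnCl2 (0.5 equiv) then gives bis[2-(furan-2-yl)ethyl]zinc F3, which is coupled with 11 using NiCl2·glyme and 4,4'-di-tert-butyl-2,2'-bipyridine in THF/DMF at rt.
- **Scope:** It sets out from 11 and comes back at 14.

(b) Step 2.
- **Risk:** The poorly soluble, aggregated dianion may substitute sluggishly. Carboxylate O-alkylation and E2 loss of HBr from the bromide may then compete.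
- **Change of approach:** The fallback reverses the order of assembly, so that only a monoanion is alkylated and the carboxyl carbon travels masked.
- **Route:** Bromide 2 is treated with lithium acetylide–ethylenediamine complex in DMSO to give tert-butyl(dimethyl)(tetradec-13-yn-1-yloxy)silane F4. n-BuLi in THF forms its lithium acetylide F5. Alkylation with commercial 4-bromo-1,1,1-trimethoxybutane in THF/DMPU gives tert-butyl(dimethyl)[(18,18,18-trimethoxyoctadec-13-yn-1-yl)oxy]silane F6. Methanolic HCl containing a little water then collapses the orthoester to the methyl ester and removes the silyl group in the same flask.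
- **Scope:** It sets out from 2 and comes back at 7.

(c) Step 4.
- **Risk:** The one-pot oxidation may stall at the aldehyde stage. Alternatively, the aldehyde may be trapped by unreacted alcohol as a hemiacetal that is oxidised to a dimeric ester.
- **Change of approach and route:** The fallback splits the change of oxidation state into two separate reactions with an isolated aldehyde. Dess–Martin periodinane in dry CH2Cl2 consumes all alcohol and delivers 8, now isolated. A Pinnick oxidation (NaClO2, NaH2PO4, 2-methyl-2-butene, t-BuOH/H2O) then takes 8 to the acid.
- **Scope:** It sets out from 7, passes through 8 and comes back at 9. No compound outside the list is made (F0).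

Further compounds
F1 | step 7 | 2-(2-bromoethyl)furan | BrCCc1ccco1
F2 | step 7 | [2-(furan-2-yl)ethyl]magnesium bromide | Br[Mg]CCc1ccco1
F3 | step 7 | bis[2-(furan-2-yl)ethyl]zinc | c1coc(CC[Zn]CCc2ccco2)c1
F4 | step 2 | tert-butyl(dimethyl)(tetradec-13-yn-1-yloxy)silane | C#CCCCCCCCCCCCCO[Si](C)(C)C(C)(C)C
F5 | step 2 | lithium acetylide of F4 | [Li+].[C-]#CCCCCCCCCCCCCO[Si](C)(C)C(C)(C)C
F6 | step 2 | tert-butyl(dimethyl)[(18,18,18-trimethoxyoctadec-13-yn-1-yl)oxy]silane | COC(OC)(OC)CCCC#CCCCCCCCCCCCCO[Si](C)(C)C(C)(C)C
F0 | step 4 | none | none
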